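The route rests on cutting C9 out of ring B (C5–C10, halimane numbering). The C8(=O)–C9(CH3)=C10 enone of an octalone is traced back to a hydrindanone in which C8 and C10 are directly bonded. In the key step, chloro(methyl)carbene adds to the C8=C10 silyl enol ether of this five-membered ring and the chlorocyclopropane opens. C9 thus enters ring B together with its methyl group and leaves the enone that later delivers the quaternary C9 and the C1=C10 alkene. The precursor is a 6-5 bicycle made from cyclopentenone in four steps. C5 (Rh catalysis) relays to C9 and C8, and an Evans alkylation sets C13.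

Key step: step 5

Remark on numbering: ring A = C1–C5, C10. Ring B = C5–C10. C11–C12 is the ethylene link, C13 is the side-chain stereocentre, and C14–C16 is the chain to the lactam.
Remark on the chemistry: the target is drawn as the hydrogen sulfate, so it is assumed that the acid is released from its pyridinium salt in the last operation and handled cold.

Step 1
Reactants: 1 cyclopent-2-en-1-one; 2 isopropenylboronic acid pinacol ester
Product: 3 (3R)-3-(prop-1-en-2-yl)cyclopentan-1-one
Conditions: Rh(acac)(C2H4)2 (cat.), (R)-BINAP, dioxane/H2O, 100 °C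
Reagents that add atoms: none
Why: In this Hayashi–Miyaura rhodium-catalysed asymmetric 1,4-addition of an alkenylboronate to a cyclic enone, the (R)-BINAP–Rh alkenyl species should add to one enone face only and set C5 as (R) in 3, following the established sense of induction for cyclopentenone.

Step 2
Reactants: 3 (3R)-3-(prop-1-en-2-yl)cyclopentan-1-one
Product: 4 4-methyl-4-[(1R)-3-oxocyclopentyl]pentanal
Conditions: Fe(acac)3 (cat.), PhSiH3, EtOH, 60 °C
Reagents that add atoms: acrolein C=CC=O
Why: In this metal-hydride hydrogen-atom-transfer Giese addition, Markovnikov H-atom transfer to the 1,1-disubstituted alkene gives the tertiary C4 radical, which adds to the β-carbon of acrolein and builds the quaternary C4 (C3, C2, C1 come from acrolein) without touching C5.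

Step 3
Reactants: 4 4-methyl-4-[(1R)-3-oxocyclopentyl]pentanal
Product: 5 (3aS)-4,4-dimethyl-2,3,3a,4,5,6-hexahydro-1H-inden-1-one
Conditions: KOH, MeOH, high dilution, 0 °C to rt
Reagents that add atoms: none
Why: In this intramolecular aldol condensation closing ring A, only attack of C10 on the aldehyde C1 can dehydrate to a conjugated enone, the bridged aldol from the aldehyde enolate is reversible, and C5 is not acidified in 4 or 5.

Step 4
Reactants: 5 (3aS)-4,4-dimethyl-2,3,3a,4,5,6-hexahydro-1H-inden-1-one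
Product: 6 triethyl{[(3aS)-4,4-dimethyl-3,3a,4,5,6,7-hexahydro-2H-inden-1-yl]oxy}silane
Conditions: Et3SiH, RhCl(PPh3)3 (cat.), toluene, 50 °C
Reagents that add atoms: triethylsilane CC[SiH](CC)CC
Why: Rh-catalysed 1,4-hydrosilylation of the fixed s-cis enone with a monohydrosilane should give the tetrasubstituted C8=C10 silyl enol ether regiospecifically, which direct enolisation of the saturated ketone would not do.

Step 5
Reactants: 6 triethyl{[(3aS)-4,4-dimethyl-3,3a,4,5,6,7-hexahydro-2H-inden-1-yl]oxy}silane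
Product: 8 (4aS)-1,5,5-trimethyl-4,4a,5,6,7,8-hexahydronaphthalen-2(3H)-one, via siloxychlorocyclopropane 7 (not isolated)
Conditions: CH3CHCl2, n-BuLi, Et2O, −35 °C; then toluene, 110 °C
Reagents that add atoms: 1,1-dichloroethane CC(Cl)Cl
Why: n-BuLi deprotonates 1,1-dichloroethane and α-elimination of LiCl gives the chloro(methyl)carbene(oid), which adds in a concerted [2+1] cheletropic mode to the only alkene present, the electron-rich C8=C10 enol ether, and so closes the cyclopropane C8–C9–C10 of 7. On heating, the isomer with chlorine syn to C5 and C7 undergoes the disrotatory two-electron cyclopropyl-to-allyl electrocyclic opening: chloride leaves C9 as the shared C8–C10 bond breaks, the five-membered ring C5–C6–C7–C8–C10 becomes the six-membered ring B, and chloride strips the silyl group from the siloxyallyl cation to give the enone. The closest known reaction type is the halocarbene ring expansion of cyclic silyl enol ethers to α-halo or α-methyl cycloalkenones, which is established for cyclopentanone-derived enol ethers. No lasting stereocentre is created, because C8, C9 and C10 all end sp2, and C5 is a spectator. The step needs chlorine on the face of C5/C7, which the larger methyl group should favour by turning away from the folded five-membered ring; it also needs cleavage of C8–C10 only, which is fixed because this bond lies opposite the carbon bearing the leaving group and the oxygen on C8 stabilises the developing cation.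

Step 6
Reactants: 8 (4aS)-1,5,5-trimethyl-4,4a,5,6,7,8-hexahydronaphthalen-2(3H)-one
Product: 10 (1S,4aS)-1,5,5-trimethyl-1-(prop-2-en-1-yl)-3,4,4a,5,6,7-hexahydronaphthalen-2(1H)-one, via potassium dienolate 9 (not isolated)
Conditions: KOt-Bu, t-BuOH/THF, rt; allyl bromide, 0 °C
Reagents that add atoms: allyl bromide C=CCBr
Why: In this deconjugative α-alkylation of the thermodynamic extended enolate (γ-deprotonation at C1), bond formation at C9 moves the alkene to C1=C10, and the stereoelectronically preferred axial attack, on the face whose only syn-axial neighbours are H5 and H7, should place the allyl group (C11) cis to H5.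

Step 7
Reactants: 10 (1S,4aS)-1,5,5-trimethyl-1-(prop-2-en-1-yl)-3,4,4a,5,6,7-hexahydronaphthalen-2(1H)-one
Product: 11 (1R,4aS)-1,5,5-trimethyl-2-methylidene-1-(prop-2-en-1-yl)-1,2,3,4,4a,5,6,7-octahydronaphthalene
Conditions: Ph3PCH3Br, KOt-Bu, toluene, 90 °C
Reagents that add atoms: methyltriphenylphosphonium bromide C[P+](c1ccccc1)(c1ccccc1)c1ccccc1.[Br-]
Why: Wittig methylenation with excess ylide in hot toluene should cope with the ketone next to the quaternary C9, and no epimerisable centre adjoins C8.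

Step 8
Reactants: 12 (4R)-4-benzyl-1,3-oxazolidin-2-one
Product: 14 (4R)-3-acryloyl-4-benzyl-1,3-oxazolidin-2-one, via lithium oxazolidinide 13 (not isolated)
Conditions: n-BuLi, THF, −78 °C; acryloyl chloride
Reagents that add atoms: acryloyl chloride C=CC(=O)Cl
Why: N-acylation of the lithiated auxiliary is the standard entry to N-enoyl oxazolidinones and does not touch the stereocentre.

Step 9
Reactants: 11 (1R,4aS)-1,5,5-trimethyl-2-methylidene-1-(prop-2-en-1-yl)-1,2,3,4,4a,5,6,7-octahydronaphthalene; 14 (4R)-3-acryloyl-4-benzyl-1,3-oxazolidin-2-one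
Product: 15 (4R)-4-benzyl-3-{(2E)-4-[(1R,4aS)-1,5,5-trimethyl-2-methylidene-1,2,3,4,4a,5,6,7-octahydronaphthalen-1-yl]but-2-enoyl}-1,3-oxazolidin-2-one
Conditions: Hoveyda–Grubbs II (cat.), CH2Cl2, 40 °C
Reagents that add atoms: none
Why: Olefin cross metathesis of the terminal allyl group with the electron-poor acrylimide should give the E-enimide, while the methylidene next to quaternary C9 and the trisubstituted C1=C10 alkene are too hindered to engage.

Step 10
Reactants: 15 (4R)-4-benzyl-3-{(2E)-4-[(1R,4aS)-1,5,5-trimethyl-2-methylidene-1,2,3,4,4a,5,6,7-octahydronaphthalen-1-yl]but-2-enoyl}-1,3-oxazolidin-2-one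
Product: 16 (4R)-4-benzyl-3-{4-[(1R,2R,4aS)-1,2,5,5-tetramethyl-1,2,3,4,4a,5,6,7-octahydronaphthalen-1-yl]butanoyl}-1,3-oxazolidin-2-one
Conditions: H2 (1 atm), Pt/C, EtOAc, rt
Reagents that add atoms: none
Why: Heterogeneous catalytic hydrogenation should saturate the enimide and the exocyclic methylidene but spare the hindered C1=C10 alkene, and the axial C11 chain on C9 shields the α face so that hydrogen arrives from the β face and leaves the C8 methyl equatorial and trans to the C9 methyl.

Step 11
Reactants: 16 (4R)-4-benzyl-3-{4-[(1R,2R,4aS)-1,2,5,5-tetramethyl-1,2,3,4,4a,5,6,7-octahydronaphthalen-1-yl]butanoyl}-1,3-oxazolidin-2-one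
Product: 18 (4R)-4-benzyl-3-[(2S)-2-{2-[(1R,2R,4aS)-1,2,5,5-tetramethyl-1,2,3,4,4a,5,6,7-octahydronaphthalen-1-yl]ethyl}pent-4-enoyl]-1,3-oxazolidin-2-one, via sodium Z-enolate 17 (not isolated)
Conditions: NaHMDS, THF, −78 °C; allyl iodide
Reagents that add atoms: allyl iodide C=CCI
Why: In this Evans alkylation the chelated Z-enolate is attacked on the face opposite the benzyl group, which for the (4R)-auxiliary should give the (2S)-imide, the C13 geometry of the target.

Step 12
Reactants: 18 (4R)-4-benzyl-3-[(2S)-2-{2-[(1R,2R,4aS)-1,2,5,5-tetramethyl-1,2,3,4,4a,5,6,7-octahydronaphthalen-1-yl]ethyl}pent-4-enoyl]-1,3-oxazolidin-2-one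
Product: 19 (2S)-2-{2-[(1R,2R,4aS)-1,2,5,5-tetramethyl-1,2,3,4,4a,5,6,7-octahydronaphthalen-1-yl]ethyl}pent-4-en-1-ol
Conditions: LiBH4, H2O (1 equiv), Et2O, 0 °C
Reagents that add atoms: none
Why: Reductive cleavage of the N-acyl oxazolidinone with LiBH4 should give the primary alcohol without epimerising C13 or touching either alkene.

Step 13
Reactants: 20 2,5-dimethoxy-2,5-dihydrofuran; 21 3-methylbutan-1-amine
Product: 23 1-(3-methylbutyl)-1,5-dihydro-2H-pyrrol-2-one, via (Z)-but-2-enedial 22 (not isolated)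
Conditions: aq HCl, rt
Reagents that add atoms: none
Why: Acid hydrolysis of the bis-acetal unmasks (Z)-butenedial, which condenses with the primary amine in a Paal–Knorr-type manner to a 2-hydroxypyrrole tautomer that should settle as the conjugated γ-lactam.

Step 14
Reactants: 23 1-(3-methylbutyl)-1,5-dihydro-2H-pyrrol-2-one
Product: 25 3-bromo-1-(3-methylbutyl)-1,5-dihydro-2H-pyrrol-2-one, via dibromolactam 24 (not isolated)
Conditions: Br2, CH2Cl2, 0 °C; Et3N, 0 °C to rt
Reagents that add atoms: bromine BrBr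
Why: Bromine addition followed by base-induced loss of HBr, which starts at the acidic C3–H, is the standard α-bromination of a conjugated carbonyl compound and leaves bromine at C3.

Step 15
Reactants: 19 (2S)-2-{2-[(1R,2R,4aS)-1,2,5,5-tetramethyl-1,2,3,4,4a,5,6,7-octahydronaphthalen-1-yl]ethyl}pent-4-en-1-ol; 25 3-bromo-1-(3-methylbutyl)-1,5-dihydro-2H-pyrrol-2-one
Product: 27 3-{(4R)-4-(hydroxymethyl)-6-[(1R,2R,4aS)-1,2,5,5-tetramethyl-1,2,3,4,4a,5,6,7-octahydronaphthalen-1-yl]hexyl}-1-(3-methylbutyl)-1,5-dihydro-2H-pyrrol-2-one, via bis-borane 26 (not isolated)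
Conditions: 9-BBN (2.2 equiv), THF, rt; then 25, PdCl2(dppf) (cat.), AsPh3, Cs2CO3, DMF/H2O, rt
Reagents that add atoms: none
Why: 9-BBN hydroborates only the terminal alkene in the anti-Markovnikov sense (the alcohol travels as its borinate), and a B-alkyl Suzuki–Miyaura coupling with the α-bromo enone-type partner should form C16–C17 without disturbing a stereocentre.

Step 16
Reactants: 27 3-{(4R)-4-(hydroxymethyl)-6-[(1R,2R,4aS)-1,2,5,5-tetramethyl-1,2,3,4,4a,5,6,7-octahydronaphthalen-1-yl]hexyl}-1-(3-methylbutyl)-1,5-dihydro-2H-pyrrol-2-one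
Product: 29 CNP0218721.1 (target hydrogen sulfate), via pyridinium sulfate 28 (not isolated)
Conditions: SO3·pyridine, pyridine, 0 °C to rt; Dowex 50W (H+), MeOH, 0 °C
Reagents that add atoms: sulfur trioxide–pyridine complex O=S(=O)([O-])[n+]1ccccc1
Why: O-sulfation of the only hydroxy group with SO3·pyridine followed by cold cation exchange should give the hydrogen sulfate while the alkene and lactam stay untouched.

Compound list
1 | cyclopent-2-en-1-one | O=C1C=CCC1 | starting material
2 | isopropenylboronic acid pinacol ester | C=C(C)B1OC(C)(C)C(C)(C)O1 | starting material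
3 | (3R)-3-(prop-1-en-2-yl)cyclopentan-1-one | C=C(C)[C@@H]1CCC(=O)C1 | intermediate
4 | 4-methyl-4-[(1R)-3-oxocyclopentyl]pentanal | O=CCCC(C)(C)[C@@H]1CCC(=O)C1 | intermediate
5 | (3aS)-4,4-dimethyl-2,3,3a,4,5,6-hexahydro-1H-inden-1-one | O=C1C2=CCCC(C)(C)[C@@H]2CC1 | intermediate
6 | triethyl{[(3aS)-4,4-dimethyl-3,3a,4,5,6,7-hexahydro-2H-inden-1-yl]oxy}silane | CC[Si](CC)(CC)OC1=C2CCCC(C)(C)[C@@H]2CC1 | intermediate
7 | siloxychlorocyclopropane: 1-chloro-1-methylcyclopropane fused across C8–C10 of 6, OSiEt3 on C8, C5 as in 6, epimers at the new centres | CC1(Cl)C2(O[Si](CC)(CC)CC)CC[C@@H]3C12CCCC3(C)C | intermediate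
8 | (4aS)-1,5,5-trimethyl-4,4a,5,6,7,8-hexahydronaphthalen-2(3H)-one | CC1=C2CCCC(C)(C)[C@@H]2CCC1=O | intermediate
9 | potassium dienolate of 8 (C8–O−, C8=C9, C10=C1) | [K+].[O-]C1=C(C)C2=CCCC(C)(C)[C@@H]2CC1 | intermediate
10 | (1S,4aS)-1,5,5-trimethyl-1-(prop-2-en-1-yl)-3,4,4a,5,6,7-hexahydronaphthalen-2(1H)-one | C=CC[C@@]1(C)C2=CCCC(C)(C)[C@@H]2CCC1=O | intermediate
11 | (1R,4aS)-1,5,5-trimethyl-2-methylidene-1-(prop-2-en-1-yl)-1,2,3,4,4a,5,6,7-octahydronaphthalene | C=CC[C@@]1(C)C2=CCCC(C)(C)[C@@H]2CCC1=C | intermediate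
12 | (4R)-4-benzyl-1,3-oxazolidin-2-one | O=C1OC[C@@H](Cc2ccccc2)N1 | starting material
13 | lithium salt of 12 | [Li+].O=C1OC[C@@H](Cc2ccccc2)[N-]1 | intermediate
14 | (4R)-3-acryloyl-4-benzyl-1,3-oxazolidin-2-one | C=CC(=O)N1[C@H](Cc2ccccc2)COC1=O | intermediate
15 | (4R)-4-benzyl-3-{(2E)-4-[(1R,4aS)-1,5,5-trimethyl-2-methylidene-octahydronaphthalen-1-yl]but-2-enoyl}-1,3-oxazolidin-2-one | O=C(/C=C/C[C@@]1(C)C2=CCCC(C)(C)[C@@H]2CCC1=C)N1[C@H](Cc2ccccc2)COC1=O | intermediate
16 | (4R)-4-benzyl-3-{4-[(1R,2R,4aS)-1,2,5,5-tetramethyl-octahydronaphthalen-1-yl]butanoyl}-1,3-oxazolidin-2-one | O=C(CCC[C@@]1(C)C2=CCCC(C)(C)[C@@H]2CC[C@H]1C)N1[C@H](Cc2ccccc2)COC1=O | intermediate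
17 | sodium Z-enolate of 16 | [Na+].[O-]/C(=C\CC[C@@]1(C)C2=CCCC(C)(C)[C@@H]2CC[C@H]1C)N1[C@H](Cc2ccccc2)COC1=O | intermediate
18 | (4R)-4-benzyl-3-[(2S)-2-{2-[(1R,2R,4aS)-1,2,5,5-tetramethyl-octahydronaphthalen-1-yl]ethyl}pent-4-enoyl]-1,3-oxazolidin-2-one | C=CC[C@H](CC[C@@]1(C)C2=CCCC(C)(C)[C@@H]2CC[C@H]1C)C(=O)N1[C@H](Cc2ccccc2)COC1=O | intermediate
19 | (2S)-2-{2-[(1R,2R,4aS)-1,2,5,5-tetramethyl-octahydronaphthalen-1-yl]ethyl}pent-4-en-1-ol | C=CC[C@H](CC[C@@]1(C)C2=CCCC(C)(C)[C@@H]2CC[C@H]1C)CO | intermediate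
20 | 2,5-dimethoxy-2,5-dihydrofuran | COC1C=CC(OC)O1 | starting material
21 | 3-methylbutan-1-amine | CC(C)CCN | starting material
22 | (Z)-but-2-enedial | O=C/C=C\C=O | intermediate
23 | 1-(3-methylbutyl)-1,5-dihydro-2H-pyrrol-2-one | CC(C)CCN1CC=CC1=O | intermediate
24 | 3,4-dibromo-1-(3-methylbutyl)pyrrolidin-2-one | CC(C)CCN1CC(Br)C(Br)C1=O | intermediate
25 | 3-bromo-1-(3-methylbutyl)-1,5-dihydro-2H-pyrrol-2-one | CC(C)CCN1CC=C(Br)C1=O | intermediate
26 | bis-borane: C16-(9-BBN) alkylborane and O-(9-BBN) borinate of 19 | C(CCB1C2CCCC1CCC2)[C@H](CC[C@@]3(C)C4=CCCC(C)(C)[C@@H]4CC[C@H]3C)COB5C6CCCC5CCC6 | intermediate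
27 | 3-{(4R)-4-(hydroxymethyl)-6-[(1R,2R,4aS)-1,2,5,5-tetramethyl-octahydronaphthalen-1-yl]hexyl}-1-(3-methylbutyl)-1,5-dihydro-2H-pyrrol-2-one | CC(C)CCN1CC=C(CCC[C@H](CC[C@@]2(C)C3=CCCC(C)(C)[C@@H]3CC[C@H]2C)CO)C1=O | intermediate
28 | pyridinium salt of 29 | CC(C)CCN1CC=C(CCC[C@H](CC[C@@]2(C)C3=CCCC(C)(C)[C@@H]3CC[C@H]2C)COS(=O)(=O)[O-])C1=O.c1cc[nH+]cc1 | intermediate
29 | CNP0218721.1, hydrogen sulfate of 27 | CC(C)CCN1CC=C(CCC[C@H](CC[C@@]2(C)C3=CCCC(C)(C)[C@@H]3CC[C@H]2C)COS(=O)(=O)O)C1=O | target

Total step count: 16. Longest linear sequence: 13 (steps 1–7, 9–12, 15, 16).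

Steps most likely to fail

**Step 5.** Two things may go wrong.
- The short-lived carbene may rearrange by 1,2-hydrogen shift faster than the crowded tetrasubstituted enol ether captures it.
- The carbene may add with chlorine on the face away from C5/C7, which blocks the electrocyclic opening.

The fallback sets out from 6. Dibromocarbene (CHBr3, KOt-Bu, pentane, −20 °C) should give the dibromocyclopropane F1, in which one bromine is necessarily syn to C5/C7. Warming, or AgBF4, should then open it to the α-bromo enone F2. A Negishi methylation (Me2Zn, PdCl2(dppf), THF) puts the methyl group on C9 and comes back to the route at 8.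

**Step 10.** Three things may go wrong.
- Hydrogen delivery to the methylidene may show poor facial selectivity.
- The exocyclic double bond may migrate into ring B before it is reduced.
- The C1=C10 alkene may be partly reduced.

The fallback sets out from 10 and sets C8 by a radical instead of on a metal surface. MeMgBr/CeCl3 should give the tertiary alcohol F3. Methyl oxalyl chloride with DMAP gives the methyl oxalate F4. A Barton–McCombie-type deoxygenation (Bu3SnH, AIBN, toluene, reflux) lets the C8 radical take hydrogen from the open β face and gives the allyl tetramethyloctalin F5. Cross metathesis with 14 gives the enimide F6, in which only the conjugated alkene remains to be hydrogenated (H2, Pd/C), and the route is rejoined at 16.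

**Step 6.** O-allylation, a second alkylation at C7, or deprotonation at C5 instead of C1 may erode the yield, the position of the alkene and the integrity of C5. The fallback sets out from 8. The thermodynamic dienolate is trapped on oxygen with allyl chloroformate to give the allyl dienyl carbonate F7. A palladium-catalysed decarboxylative Tsuji–Trost allylation (Pd(PPh3)4, THF, rt) then forms the C9–C11 bond under neutral conditions with one equivalent of allyl donor and comes back to the route at 10.

Further compounds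
F1 | step 5 | dibromocyclopropane fused across C8–C10 of 6 | BrC1(Br)C2(O[Si](CC)(CC)CC)CC[C@@H]3C12CCCC3(C)C
F2 | step 5 | (4aS)-1-bromo-5,5-dimethyl-4,4a,5,6,7,8-hexahydronaphthalen-2(3H)-one | BrC1=C2CCCC(C)(C)[C@@H]2CCC1=O
F3 | step 10 | (1S,4aS)-1,2,5,5-tetramethyl-1-(prop-2-en-1-yl)-1,2,3,4,4a,5,6,7-octahydronaphthalen-2-ol (C8 epimers) | C=CC[C@@]1(C)C2=CCCC(C)(C)[C@@H]2CCC1(C)O
F4 | step 10 | methyl oxalate of F3 | C=CC[C@@]1(C)C2=CCCC(C)(C)[C@@H]2CCC1(C)OC(=O)C(=O)OC
F5 | step 10 | (1R,2R,4aS)-1,2,5,5-tetramethyl-1-(prop-2-en-1-yl)-1,2,3,4,4a,5,6,7-octahydronaphthalene | C=CC[C@@]1(C)C2=CCCC(C)(C)[C@@H]2CC[C@H]1C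
F6 | step 10 | (4R)-4-benzyl-3-{(2E)-4-[(1R,2R,4aS)-1,2,5,5-tetramethyl-octahydronaphthalen-1-yl]but-2-enoyl}-1,3-oxazolidin-2-one | O=C(/C=C/C[C@@]1(C)C2=CCCC(C)(C)[C@@H]2CC[C@H]1C)N1[C@H](Cc2ccccc2)COC1=O
F7 | step 6 | allyl (4aS)-1,5,5-trimethyl-3,4,4a,5,6,7-hexahydronaphthalen-2-yl carbonate | C=CCOC(=O)OC1=C(C)C2=CCCC(C)(C)[C@@H]2CC1
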